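**Strategy.** The 14-membered ring is opened between C9 and C10: a seco-diyne with methyl-capped alkynes at both carbons is closed by ring-closing alkyne metathesis. One operation forms the C9≡C10 bond and the macrocycle while leaving the C1=C2 enone and the C3–C4 epoxide untouched. The step exploits the C8–C9(=O)–C10 ketone segment of the ring: stored as an alkyne, C9 cannot enolise, so the C8 stereocentre with its C19 acetoxymethyl arm is configurationally locked, and the acetate later steers water to C9. The precursor is an open-chain E-enone made by aldol condensation of a C10–C14/C1 ketone (Evans aldol) with a C2–C9 epoxy aldehyde (auxiliary hydroxymethylation, Suzuki coupling, Sharpless epoxidation).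

Key step: step 21

Remarks on the chemistry (assumptions):
- Ring numbering: C1 (isopropyl-bearing alkene carbon), C2 (alkene CH), C3/C4 (epoxide, methyl on C4), C5–C7, C8 (bears C19), C9, C10, C11, C12 (methyl), C13 (oxygen), C14 (enone carbonyl).
- Seco-diyne 35 and cycloalkyne 36 carry the target configuration at C3, C4, C8, C12 and C13 and the E-enone (C14 trans to C3); the C19 acetate and C13 TBS ether are kept.
- Two assumptions are made: the silanolate-ligated molybdenum alkylidyne tolerates the γ,δ-epoxy enone, and diethyl L-(+)-tartrate gives the (2S,3R)-epoxy alcohol from the Z-allylic alcohol, as for neryl-type substrates.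

**Fragment B (C10–C14, C1, isopropyl)**

Step 1
Reactants: 1 4-methylpentanal
Product: 2 4-methyl-2-methylidenepentanal
Conditions: aq. CH2O, pyrrolidine (10 mol%), propanoic acid (10 mol%), iPrOH, 45 °C
Reagents that add atoms: formaldehyde, C=O
Why: Amine/acid-catalysed Mannich-type α-methylenation (aldol condensation with formaldehyde) of a linear aldehyde is established and gives the 2-alkylacrolein that serves as a masked C14 ketone, with no stereocentre formed.

Step 2
Reactants: 3 (S)-4-benzyl-3-propanoyl-1,3-oxazolidin-2-one; 2 4-methyl-2-methylidenepentanal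
Product: 5 (S)-4-benzyl-3-[(2S,3S)-3-hydroxy-2,6-dimethyl-4-methylideneheptanoyl]-1,3-oxazolidin-2-one, via boron enolate 4 (not isolated)
Conditions: Bu2BOTf, Et3N, CH2Cl2, −78 to 0 °C; then 2, −78 to 0 °C; then pH 7 buffer, MeOH, H2O2, 0 °C
Reagents that add atoms: none
Why: Evans syn-aldol reaction in which the Z(O)-boron enolate adds through a closed chair transition state on the face away from the benzyl group, which should set C12 and C13 together as the syn (2S,3S) pair, the α-branched enal reacting only in the 1,2 sense.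

Step 3
Reactants: 5 aldol adduct
Product: 6 (S)-4-benzyl-3-[(2S,3S)-3-(tert-butyldimethylsilyloxy)-2,6-dimethyl-4-methylideneheptanoyl]-1,3-oxazolidin-2-one
Conditions: TBSOTf, 2,6-lutidine, CH2Cl2, −78 to 0 °C
Reagents that add atoms: tert-butyldimethylsilyl triflate, CC(C)(C)[Si](C)(C)OS(=O)(=O)C(F)(F)F
Why: Silylation of a hindered secondary alcohol with a silyl triflate and a hindered pyridine base is routine, blocks retro-aldol cleavage in the next step and changes no stereocentre.

Step 4
Reactants: 6 silylated imide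
Product: 7 (2R,3S)-3-(tert-butyldimethylsilyloxy)-2,6-dimethyl-4-methylideneheptan-1-ol
Conditions: LiBH4, MeOH (1 equiv), THF, 0 °C
Reagents that add atoms: none
Why: Reductive removal of the oxazolidinone by hydride attack at the exocyclic imide carbonyl is standard for silylated Evans aldol products and frees C11 as a primary alcohol without touching C12 or C13.

Step 5
Reactants: 7 primary alcohol
Product: 9 (5S,6R)-5-(tert-butyldimethylsilyloxy)-2,6-dimethyl-4-methylidenedec-8-yne, via triflate 8 (not isolated)
Conditions: Tf2O, 2,6-lutidine, CH2Cl2, −78 °C; then LiC≡CCH3, THF–DMPU, −78 to −20 °C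
Reagents that add atoms: 1-propynyllithium, [Li]C#CC
Why: Primary triflates alkylate lithium acetylides by clean SN2 displacement at low temperature in a dipolar medium, so the methyl-capped alkyne (C10) is attached to C11 without disturbing the neighbouring stereocentres.

Step 6
Reactants: 9 enyne
Product: 10 (5S,6R)-5-(tert-butyldimethylsilyloxy)-2,6-dimethyldec-8-yn-4-one (fragment B ketone)
Conditions: OsO4 (2 mol%), NaIO4, 2,6-lutidine, 1,4-dioxane–H2O (3:1), rt
Reagents that add atoms: sodium periodate, [Na+].[O-]I(=O)(=O)=O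
Why: Lemieux–Johnson cleavage (catalytic dihydroxylation then periodate scission) oxidises the 1,1-disubstituted alkene much faster than the internal alkyne and unmasks the C14 ketone under buffered conditions that leave the α-silyloxy centre C13 intact.

**Fragment A (C2–C9, C19)**

Step 7
Reactants: 11 (R)-4-benzyl-1,3-oxazolidin-2-one; 12 pent-4-enoyl chloride
Product: 14 (R)-4-benzyl-3-(pent-4-enoyl)-1,3-oxazolidin-2-one, via lithium oxazolidinide 13 (not isolated)
Conditions: n-BuLi, THF, −78 °C; then 12, −78 to 0 °C
Reagents that add atoms: none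
Why: N-Acylation of the lithiated oxazolidinone with an acid chloride is the standard entry to Evans imides and creates no stereocentre.

Step 8
Reactants: 14 pentenoyl imide
Product: 16 (R)-4-benzyl-3-[(S)-2-(hydroxymethyl)pent-4-enoyl]-1,3-oxazolidin-2-one, via titanium enolate 15 (not isolated)
Conditions: TiCl4, iPr2NEt, CH2Cl2, 0 °C; then 1,3,5-trioxane, TiCl4, 0 °C
Reagents that add atoms: 1,3,5-trioxane, C1OCOCO1
Why: Titanium-enolate hydroxymethylation of an Evans imide, in which the chelated Z-enolate is attacked by Lewis-acid-activated formaldehyde on the face opposite the benzyl group, should give the S-configured C8 carrying the C19 hydroxymethyl arm.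

Step 9
Reactants: 16 hydroxymethyl imide
Product: 17 (R)-4-benzyl-3-[(S)-2-{[(tert-butyldiphenylsilyl)oxy]methyl}pent-4-enoyl]-1,3-oxazolidin-2-one
Conditions: TBDPSCl, imidazole, DMF, rt
Reagents that add atoms: tert-butyldiphenylsilyl chloride, CC(C)(C)[Si](Cl)(c1ccccc1)c1ccccc1
Why: Silylation of the primary alcohol prevents retro-aldol loss of formaldehyde and differentiates the two future arms of C8, the bulky TBDPS group being chosen because it resists the 1,3-silyl migration that would erode C8 after the next step.

Step 10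
Reactants: 17 silylated imide
Product: 18 (R)-2-{[(tert-butyldiphenylsilyl)oxy]methyl}pent-4-en-1-ol
Conditions: LiBH4, MeOH (1 equiv), Et2O, 0 °C
Reagents that add atoms: none
Why: LiBH4 reduction of the imide releases the auxiliary and gives the mono-protected 2-allylpropane-1,3-diol, whose chirality rests only on the differentiation of the two arms and is preserved by the non-migrating silyl group.

Step 11
Reactants: 18 mono-protected diol
Product: 19 (S)-2-{[(tert-butyldiphenylsilyl)oxy]methyl}pent-4-enal
Conditions: Dess–Martin periodinane, NaHCO3, CH2Cl2, 0 °C to rt; used crude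
Reagents that add atoms: none
Why: Buffered Dess–Martin oxidation converts primary alcohols into α-branched β-silyloxy aldehydes without base-induced epimerisation or β-elimination, provided the aldehyde is used at once.

Step 12
Reactants: 19 aldehyde
Product: 20 (R)-tert-butyl{[2-(2,2-dibromoethenyl)pent-4-en-1-yl]oxy}diphenylsilane
Conditions: CBr4, PPh3, CH2Cl2, 0 °C
Reagents that add atoms: carbon tetrabromide, BrC(Br)(Br)Br
Why: The first stage of the Corey–Fuchs homologation (Wittig-type dibromomethylenation) runs under nearly neutral conditions and should preserve the α-stereocentre C8.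

Step 13
Reactants: 20 dibromoalkene
Product: 22 (R)-tert-butyldiphenyl{[2-(prop-1-yn-1-yl)pent-4-en-1-yl]oxy}silane, via lithium acetylide 21 (not isolated)
Conditions: n-BuLi (2.2 equiv), THF, −78 °C; then MeI, −78 °C to rt
Reagents that add atoms: iodomethane, CI
Why: The second Corey–Fuchs stage (bromine–lithium exchange, α-elimination with 1,2-shift, deprotonation) gives the lithium acetylide, whose C-methylation delivers the methyl-capped C9 alkyne while the propargylic centre C8 is not acidic enough to suffer.

Step 14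
Reactants: 22 silyl ether
Product: 24 (R)-2-(prop-1-yn-1-yl)pent-4-en-1-yl acetate, via alcohol 23 (not isolated)
Conditions: Bu4NF, THF, 0 °C to rt; then Ac2O, pyridine, DMAP (cat.), rt
Reagents that add atoms: acetic anhydride, CC(=O)OC(C)=O
Why: Fluoride cleavage of the silyl ether and acetylation of the liberated alkoxide in the same flask exchange the base-stable protecting group for the C19 acetate needed later, without isolating the volatile alcohol.

Step 15
Reactants: 25 but-2-yn-1-ol
Product: 27 (Z)-3-iodobut-2-en-1-ol, via alkenylaluminate 26 (not isolated)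
Conditions: NaAlH2(OCH2CH2OMe)2, Et2O, 0 °C to rt; then I2, THF, −78 to 0 °C
Reagents that add atoms: iodine, [I][I]
Why: Hydroxyl-directed trans-hydroalumination of a propargylic alcohol places aluminium on C3 within a five-membered alkoxyaluminate, and iodinolysis with retention gives the iodide in which iodine and the hydroxymethyl group are cis.

Step 16
Reactants: 24 enyne acetate; 27 (Z)-3-iodobut-2-en-1-ol
Product: 29 (2R,6Z)-8-hydroxy-6-methyl-2-(prop-1-yn-1-yl)oct-6-en-1-yl acetate, via alkylborane 28 (not isolated)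
Conditions: 9-BBN, THF, 0 °C to rt; then 27, PdCl2(dppf) (5 mol%), AsPh3, Cs2CO3, DMF–H2O, rt
Reagents that add atoms: none
Why: B-alkyl Suzuki–Miyaura coupling, in which 9-BBN hydroborates the terminal alkene at C5 far faster than the hindered internal alkyne and spares the acetate, and the alkylborane couples with the vinyl iodide with retention to fix the Z (neryl-type) trisubstituted alkene C3=C4.

Step 17
Reactants: 29 Z-allylic alcohol
Product: 30 (2R)-5-[(2R,3S)-3-(hydroxymethyl)-2-methyloxiran-2-yl]-2-(prop-1-yn-1-yl)pentyl acetate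
Conditions: Ti(OiPr)4, diethyl L-(+)-tartrate, t-BuOOH, 4 Å MS, CH2Cl2, −20 °C
Reagents that add atoms: tert-butyl hydroperoxide, CC(C)(C)OO
Why: Sharpless asymmetric epoxidation of a Z-trisubstituted allylic alcohol with the L-(+)-tartrate catalyst is reagent-controlled and should set C3 and C4 as the (2S,3R)-epoxy alcohol irrespective of the remote C8 centre.

Step 18
Reactants: 30 epoxy alcohol
Product: 31 (2R)-5-[(2R,3R)-3-formyl-2-methyloxiran-2-yl]-2-(prop-1-yn-1-yl)pentyl acetate (fragment A aldehyde)
Conditions: Dess–Martin periodinane, NaHCO3, CH2Cl2, 0 °C to rt; used crude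
Reagents that add atoms: none
Why: Buffered Dess–Martin oxidation of 2,3-epoxy alcohols to epoxy aldehydes is well precedented and leaves epoxide, acetate and alkyne untouched, C3 having no tendency to epimerise under these neutral conditions.

**Union, ring closure and end game**

Step 19
Reactants: 10 fragment B ketone; 31 fragment A aldehyde
Product: 33 β-hydroxy ketone (C1–C2 aldol adduct; mixture at C1 and C2; other centres as in 35), via lithium enolate 32 (not isolated)
Conditions: LiN(iPr)2 (1.0 equiv), THF, −78 °C; then 31, −78 °C; aq. NH4Cl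
Reagents that add atoms: none
Why: Directed aldol addition in which kinetic deprotonation of the α-silyloxy ketone occurs at the less hindered C1 methylene to give the Z(O)-lithium enolate, which adds at −78 °C to the non-enolisable and highly electrophilic epoxy aldehyde faster than to the acetate, the diastereomers at C1 and C2 converging in the next step.

Step 20
Reactants: 33 β-hydroxy ketone
Product: 35 seco-diyne (E-enone; 3S,4R,8R,12R,13S; C19 acetate; C13 TBS ether; methyl-capped alkynes at C9 and C10), via mesylate 34 (not isolated)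
Conditions: MsCl, Et3N, CH2Cl2, 0 °C; then DBU, 0 °C to rt
Reagents that add atoms: none
Why: Mesylation and DBU-induced E1cB elimination of a β-hydroxy ketone should give the conjugated enone with the thermodynamically preferred E geometry (C14 trans to C3, as in tiglate-type enones), while the C19 acetate has no elimination pathway because C9 is an alkyne carbon.

Step 21
Reactants: 35 seco-diyne
Product: 36 14-membered cycloalkyne (C9≡C10; E-enone; 3S,4R,8R,12R,13S; C19 acetate; C13 TBS ether)
Conditions: Mo(≡CC6H4OMe-4)(OSiPh3)3 (10 mol%), 5 Å MS, toluene (0.002 M), rt to 60 °C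
Reagents that add atoms: none
Why: The molybdenum alkylidyne undergoes [2+2] cycloaddition and cycloreversion with each methyl-capped alkyne through metallacyclobutadienes, expelling but-2-yne (trapped by the 5 Å sieves) and finally joining C9 to C10 as the ring alkyne. The closest known reaction type is ring-closing alkyne metathesis of bis(methylalkynes) to 12- to 18-membered cycloalkynes with silanolate-ligated alkylidynes, which tolerate ketones, esters and silyl ethers. The single ring formed is the 14-membered carbocycle, closed end to end at C9≡C10 as an unstrained macrocyclisation in which the E-enone and the epoxide pre-organise part of the chain. No stereocentre is created and C3, C4, C8, C12 and C13 are not touched, C8 remaining a propargylic centre that cannot enolise. The step needs chemoselectivity for the alkynes over the C1=C2 alkene, which alkylidynes do not engage, and cyclisation over oligomerisation, which high dilution and irreversible removal of but-2-yne secure. The substrate offers two unhindered CH3–C≡C termini, one on the C11 methylene and one on the C8 methine, the pattern these catalysts accept best.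

Step 22
Reactants: 36 cycloalkyne
Product: 37 C9 ketone (β-acetoxy ketone; 3S,4R,8S,12R,13S; C19 acetate; C13 TBS ether)
Conditions: Ph3PAuNTf2 (5 mol%), 1,4-dioxane–H2O (20:1), rt
Reagents that add atoms: water, O
Why: Gold-catalysed alkyne hydration with anchimeric assistance, in which the carbonyl oxygen of the C19 acetate attacks the gold-activated alkyne at C9 in a 6-exo-dig mode, water opens the resulting dioxanylium ion and protodeauration gives the C9 ketone with the acetate returned to C19 under nearly neutral conditions that should not epimerise C8.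

Step 23
Reactants: 37 silyl ether
Product: 38 C13 alcohol (C19 acetate retained)
Conditions: Et3N·3HF, MeCN, rt
Reagents that add atoms: none
Why: Amine-buffered hydrogen fluoride cleaves the α-keto silyl ether without the basicity that would trigger β-elimination of the C19 acetate and is mild enough to spare the trisubstituted epoxide.

Step 24
Reactants: 38 monoacetate
Product: 39 target, (1E,3S,4R,8S,12R,13S)-13-hydroxy-8-(hydroxymethyl)-1-isopropyl-4,12-dimethyl-3,4-epoxycyclotetradec-1-ene-9,14-dione
Conditions: immobilised Candida antarctica lipase B, pH 7 phosphate buffer–acetone (4:1), 30 °C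
Reagents that add atoms: none
Why: Lipase-catalysed hydrolysis of an unhindered primary acetate at pH 7 unveils the acid- and base-sensitive β-hydroxy ketone last, under conditions that cannot epimerise C8, dehydrate C8–C19 or open the epoxide.

**Compound list**

1 | 4-methylpentanal | CC(C)CCC=O | starting material
2 | 4-methyl-2-methylidenepentanal | CC(C)CC(=C)C=O | intermediate
3 | (S)-4-benzyl-3-propanoyl-1,3-oxazolidin-2-one | CCC(=O)N1[C@@H](Cc2ccccc2)COC1=O | starting material
4 | dibutylboron Z-enolate of 3 | CCCCB(CCCC)O/C(=C\C)N1[C@@H](Cc2ccccc2)COC1=O | intermediate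
5 | (S)-4-benzyl-3-[(2S,3S)-3-hydroxy-2,6-dimethyl-4-methylideneheptanoyl]-1,3-oxazolidin-2-one | O=C1OC[C@H](Cc2ccccc2)N1C(=O)[C@@H](C)[C@H](O)C(=C)CC(C)C | intermediate
6 | TBS ether of 5 | O=C1OC[C@H](Cc2ccccc2)N1C(=O)[C@@H](C)[C@H](O[Si](C)(C)C(C)(C)C)C(=C)CC(C)C | intermediate
7 | (2R,3S)-3-(tert-butyldimethylsilyloxy)-2,6-dimethyl-4-methylideneheptan-1-ol | OC[C@@H](C)[C@H](O[Si](C)(C)C(C)(C)C)C(=C)CC(C)C | intermediate
8 | primary triflate of 7 | FC(F)(F)S(=O)(=O)OC[C@@H](C)[C@H](O[Si](C)(C)C(C)(C)C)C(=C)CC(C)C | intermediate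
9 | (5S,6R)-5-(tert-butyldimethylsilyloxy)-2,6-dimethyl-4-methylidenedec-8-yne | CC#CC[C@@H](C)[C@H](O[Si](C)(C)C(C)(C)C)C(=C)CC(C)C | intermediate
10 | (5S,6R)-5-(tert-butyldimethylsilyloxy)-2,6-dimethyldec-8-yn-4-one | CC#CC[C@@H](C)[C@H](O[Si](C)(C)C(C)(C)C)C(=O)CC(C)C | intermediate
11 | (R)-4-benzyl-1,3-oxazolidin-2-one | O=C1N[C@H](Cc2ccccc2)CO1 | starting material
12 | pent-4-enoyl chloride | C=CCCC(Cl)=O | starting material
13 | N-lithio derivative of 11 | [Li]N1[C@H](Cc2ccccc2)COC1=O | intermediate
14 | (R)-4-benzyl-3-(pent-4-enoyl)-1,3-oxazolidin-2-one | C=CCCC(=O)N1[C@H](Cc2ccccc2)COC1=O | intermediate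
15 | trichlorotitanium Z-enolate of 14 | Cl[Ti](Cl)(Cl)O/C(=C\CC=C)N1[C@H](Cc2ccccc2)COC1=O | intermediate
16 | (R)-4-benzyl-3-[(S)-2-(hydroxymethyl)pent-4-enoyl]-1,3-oxazolidin-2-one | C=CC[C@@H](CO)C(=O)N1[C@H](Cc2ccccc2)COC1=O | intermediate
17 | TBDPS ether of 16 | C=CC[C@@H](CO[Si](c1ccccc1)(c1ccccc1)C(C)(C)C)C(=O)N1[C@H](Cc2ccccc2)COC1=O | intermediate
18 | (R)-2-{[(tert-butyldiphenylsilyl)oxy]methyl}pent-4-en-1-ol | C=CC[C@@H](CO[Si](c1ccccc1)(c1ccccc1)C(C)(C)C)CO | intermediate
19 | (S)-2-{[(tert-butyldiphenylsilyl)oxy]methyl}pent-4-enal | C=CC[C@@H](CO[Si](c1ccccc1)(c1ccccc1)C(C)(C)C)C=O | intermediate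
20 | (R)-tert-butyl{[2-(2,2-dibromoethenyl)pent-4-en-1-yl]oxy}diphenylsilane | C=CC[C@@H](CO[Si](c1ccccc1)(c1ccccc1)C(C)(C)C)C=C(Br)Br | intermediate
21 | lithium acetylide from 20 | C=CC[C@@H](CO[Si](c1ccccc1)(c1ccccc1)C(C)(C)C)C#C[Li] | intermediate
22 | (R)-tert-butyldiphenyl{[2-(prop-1-yn-1-yl)pent-4-en-1-yl]oxy}silane | C=CC[C@@H](CO[Si](c1ccccc1)(c1ccccc1)C(C)(C)C)C#CC | intermediate
23 | (R)-2-(prop-1-yn-1-yl)pent-4-en-1-ol | C=CC[C@@H](CO)C#CC | intermediate
24 | (R)-2-(prop-1-yn-1-yl)pent-4-en-1-yl acetate | C=CC[C@@H](COC(C)=O)C#CC | intermediate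
25 | but-2-yn-1-ol | CC#CCO | starting material
26 | sodium cyclic alkenyl(alkoxy)aluminate from 25 (Al on C3, cis to CH2O) | C/C1=C/CO[Al-]1(OCCOC)OCCOC.[Na+] | intermediate
27 | (Z)-3-iodobut-2-en-1-ol | OC/C=C(/C)I | intermediate
28 | B-alkyl-9-borabicyclo[3.3.1]nonane from 24 (boron on C5) | B1(CCC[C@@H](COC(C)=O)C#CC)C2CCCC1CCC2 | intermediate
29 | (2R,6Z)-8-hydroxy-6-methyl-2-(prop-1-yn-1-yl)oct-6-en-1-yl acetate | OC/C=C(/C)CCC[C@@H](COC(C)=O)C#CC | intermediate
30 | (2R)-5-[(2R,3S)-3-(hydroxymethyl)-2-methyloxiran-2-yl]-2-(prop-1-yn-1-yl)pentyl acetate | OC[C@@H]1O[C@]1(C)CCC[C@@H](COC(C)=O)C#CC | intermediate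
31 | (2R)-5-[(2R,3R)-3-formyl-2-methyloxiran-2-yl]-2-(prop-1-yn-1-yl)pentyl acetate | O=C[C@@H]1O[C@]1(C)CCC[C@@H](COC(C)=O)C#CC | intermediate
32 | lithium Z(O)-enolate of 10 (C14–C1) | CC#CC[C@@H](C)[C@H](O[Si](C)(C)C(C)(C)C)/C(O[Li])=C/C(C)C | intermediate
33 | β-hydroxy ketone, open chain (C2 hydroxyl, C1 isopropyl; mixture at C1/C2) | CC#CC[C@@H](C)[C@H](O[Si](C)(C)C(C)(C)C)C(=O)C(C(C)C)C(O)[C@@H]1O[C@]1(C)CCC[C@@H](COC(C)=O)C#CC | intermediate
34 | C2 mesylate of 33 | CC#CC[C@@H](C)[C@H](O[Si](C)(C)C(C)(C)C)C(=O)C(C(C)C)C(OS(C)(=O)=O)[C@@H]1O[C@]1(C)CCC[C@@H](COC(C)=O)C#CC | intermediate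
35 | seco-diyne (E-enone; 3S,4R,8R,12R,13S) | CC#CC[C@@H](C)[C@H](O[Si](C)(C)C(C)(C)C)C(=O)/C(C(C)C)=C/[C@@H]1O[C@]1(C)CCC[C@@H](COC(C)=O)C#CC | intermediate
36 | 14-membered cycloalkyne (C9≡C10; 3S,4R,8R,12R,13S) | CC(C)/C1=C\[C@@H]2O[C@]2(C)CCC[C@@H](COC(C)=O)C#CC[C@@H](C)[C@H](O[Si](C)(C)C(C)(C)C)C1=O | intermediate
37 | C9 ketone with C19 acetate and C13 TBS ether (3S,4R,8S,12R,13S) | CC(C)/C1=C\[C@@H]2O[C@]2(C)CCC[C@@H](COC(C)=O)C(=O)CC[C@@H](C)[C@H](O[Si](C)(C)C(C)(C)C)C1=O | intermediate
38 | C13 alcohol with C19 acetate | CC(C)/C1=C\[C@@H]2O[C@]2(C)CCC[C@@H](COC(C)=O)C(=O)CC[C@@H](C)[C@H](O)C1=O | intermediate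
39 | (1E,3S,4R,8S,12R,13S)-13-hydroxy-8-(hydroxymethyl)-1-isopropyl-4,12-dimethyl-3,4-epoxycyclotetradec-1-ene-9,14-dione | CC(C)/C1=C\[C@@H]2O[C@]2(C)CCC[C@@H](CO)C(=O)CC[C@@H](C)[C@H](O)C1=O | target

**Totals and risks**

Total step count: 24. Longest linear sequence: 17 steps (steps 7–14, 16–24, from 11 to 39).

Steps most likely to fail:

1. Step 22 (hydration). Water may be delivered to C10 instead of C9 if the C14 carbonyl or the C13 silyl ether oxygen competes with the acetate for the activated alkyne, or the catalyst may activate the epoxide. Fallback, setting out from cycloalkyne 36: lipase deacetylation gives the homopropargylic alcohol F1; silylation with (HMe2Si)2NH gives the dimethylsilyl ether F2; platinum-catalysed intramolecular hydrosilylation (Pt2[(CH2=CHSiMe2)2O]3, THF, rt) closes the five-membered alkylidene oxasilolane F3 by syn 5-exo addition with silicon on C9; Tamao oxidation (H2O2, KF, KHCO3, THF–MeOH, 0 °C) gives the β-hydroxy ketone F4, still silylated at C13; desilylation with Et3N·3HF as in step 23 returns to the route at target 39.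

2. Step 21 (ring-closing alkyne metathesis). Oligomerisation may outrun cyclisation of the conformationally restricted seco-diyne, or the catalyst may be deactivated by chelation to the γ,δ-epoxy enone. Fallback, setting out from ketone 10 and epoxy alcohol 30: the C9≡C10 bond is made intermolecularly by alkyne cross-metathesis with the same alkylidyne (excess 10, 5 Å MS, toluene), giving the open-chain keto epoxy alcohol F5 before any enone exists; Dess–Martin oxidation gives the keto epoxy aldehyde F6; intramolecular aldol addition at high dilution (LiN(SiMe3)2, THF, −78 °C) closes the ring at C1–C2 to the macrocyclic aldol F7; mesylation to F8 and DBU elimination return to the route at cycloalkyne 36.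

3. Step 20 (with step 19, enone formation). The elimination may proceed without geometric control at C1=C2, and the base may epimerise C13 or reverse the aldol. Fallback, setting out from ketone 10 through its lithium enolate 32: C-phosphinylation with ClP(OEt)2 gives the α-phosphonite ketone F9 (not isolated), which is oxidised in air to the diethyl β-ketophosphonate F10; Horner–Wadsworth–Emmons olefination of epoxy aldehyde 31 with F10 (Ba(OH)2, wet THF, rt) forms C1=C2 in one operation and returns to the route at seco-diyne 35.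

**Further compounds**

F1 | step 22 | cycloalkyne with free C19 hydroxyl and C13 TBS ether | CC(C)/C1=C\[C@@H]2O[C@]2(C)CCC[C@@H](CO)C#CC[C@@H](C)[C@H](O[Si](C)(C)C(C)(C)C)C1=O
F2 | step 22 | C19 dimethylsilyl ether of F1 | CC(C)/C1=C\[C@@H]2O[C@]2(C)CCC[C@@H](CO[SiH](C)C)C#CC[C@@H](C)[C@H](O[Si](C)(C)C(C)(C)C)C1=O
F3 | step 22 | alkylidene oxasilolane (Si on C9, O on C19, exocyclic C9=C10 with H cis to Si) | CC(C)/C1=C\[C@@H]2O[C@]2(C)CCC[C@H]3CO[Si](C)(C)/C3=C/C[C@@H](C)[C@H](O[Si](C)(C)C(C)(C)C)C1=O
F4 | step 22 | C9 ketone with free C19 hydroxyl and C13 TBS ether | CC(C)/C1=C\[C@@H]2O[C@]2(C)CCC[C@@H](CO)C(=O)CC[C@@H](C)[C@H](O[Si](C)(C)C(C)(C)C)C1=O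
F5 | step 21 | open-chain C9≡C10 alkyne with C14 ketone and C2 hydroxyl (epoxy alcohol) | OC[C@@H]1O[C@]1(C)CCC[C@@H](COC(C)=O)C#CC[C@@H](C)[C@H](O[Si](C)(C)C(C)(C)C)C(=O)CC(C)C
F6 | step 21 | open-chain keto epoxy aldehyde (C2 aldehyde, C14 ketone) | O=C[C@@H]1O[C@]1(C)CCC[C@@H](COC(C)=O)C#CC[C@@H](C)[C@H](O[Si](C)(C)C(C)(C)C)C(=O)CC(C)C
F7 | step 21 | macrocyclic aldol (C2 hydroxyl, C1 isopropyl, C9≡C10) | CC(C)C1C(O)[C@@H]2O[C@]2(C)CCC[C@@H](COC(C)=O)C#CC[C@@H](C)[C@H](O[Si](C)(C)C(C)(C)C)C1=O
F8 | step 21 | C2 mesylate of F7 | CC(C)C1C(OS(C)(=O)=O)[C@@H]2O[C@]2(C)CCC[C@@H](COC(C)=O)C#CC[C@@H](C)[C@H](O[Si](C)(C)C(C)(C)C)C1=O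
F9 | step 20 | C1 diethyl phosphonite of ketone 10 | CC#CC[C@@H](C)[C@H](O[Si](C)(C)C(C)(C)C)C(=O)C(C(C)C)P(OCC)OCC
F10 | step 20 | C1 diethyl phosphonate of ketone 10 (β-ketophosphonate) | CC#CC[C@@H](C)[C@H](O[Si](C)(C)C(C)(C)C)C(=O)C(C(C)C)P(=O)(OCC)OCC
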